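The numbers in the tables were generated by integration for an exercise; noise was put on by code.

**Small charge.** With a small charge of J, 0.19 M against 0.30 M of X, the south run still kept just 56% of its X at 2.50 h.

all flasks: X 0.30 M

| charge | J | remark | time |
|---|---|---|---|
| south | 0.19 M | run made earlier |  |
| north-east | 0.42 M | run made earlier |  |
| oak | 0.360 M |  | 2.5 h |
| larch | 0.540 M |  | 2.5 h |

| run | time / h | L / % | X / % | G / % | D / % |
|---|---|---|---|---|---|
| south | 0.167 | 3 | 93 | 0 | 5 |
| south | 0.500 | 7 | 81 | 0 | 7 |
| south | 0.833 | 8 | 79 | 2 | 12 |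
| south | 1.33 | 14 | 67 | 1 | 15 |
| south | 2.00 | 14 | 63 | 1 | 18 |
| south | 2.50 | 15 | 56 | 1 | 18 |
| north-east | 0.417 | 13 | 71 | 2 | 16 |
| north-east | 0.833 | 18 | 57 | 6 | 22 |
| north-east | 1.33 | 23 | 45 | 8 | 23 |
| north-east | 1.50 | 23 | 39 | 8 | 27 |
| north-east | 2.00 | 27 | 30 | 17 | 25 |
| north-east | 2.50 | 31 | 30 | 19 | 24 |

(each reading ± 1.5 percentage points)

* which of these there is most of at the end, counted by the X in it, oak (D / X / L / G)
* which of these there is most of at the end, counted by the X in it, larch (D / X / L / G)
* amount of the one of these that there is most of at the end, in percent of the X charged, oak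
* amount of the one of these that there is most of at the end, in percent of the X charged, larch

- percent here means X units held: one Q counts as two
- what is said of D includes Q
- candidate steps: J + L -> G; J -> E; X + J -> L; J + D -> G; X + D <-> Q; X + J -> D
- in an amount of D, one Q counts as one D

**Turns.** I worked with the fraction left and called the logarithm of its inverse the turns: 0.580 for south and 1.20 for north-east at that time. Per molar of J charged these give 3.05 L mol⁻¹ and 2.87 L mol⁻¹, which are close, so at this X charge and time I took turns as proportional to J, with the mean 2.96 L mol⁻¹. That gives oak 1.07 turns and larch 1.60.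

**Break-even.** L's selectivity, L made per X lost, read 0.341 in south and 0.443 in north-east, mean 0.392. X left equals L where the fraction left is that share over one plus that share, so the break-even turns are 1.27. Oak lies below this, so I expected X to lead at 34.3%. Larch lies above it, so I expected L to lead at 31.3%.

**One number?** Each run's own share gives a break-even of 1.18 or 1.37, and both lie between oak and larch . The order survives, but larch's L spreads from 27.2% to 35.4%.

**Forecast.** It named X at 34% for oak and L at 35% for larch, higher than my L, and it reckoned with a split of “about 42% to L and 58% to D”.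

**Result.** Oak gave X at 34.2%, and larch gave L at 33.1%.

    J + L → G (k = 7.70 × 10⁻⁴ L mol⁻¹ min⁻¹)
    J → E (k = 3.50 × 10⁻⁶ min⁻¹)
    X + J → L (k = 0.0140 L mol⁻¹ min⁻¹)
    J + D → G (k = 0.0250 L mol⁻¹ min⁻¹)
    X + D ⇌ Q, settled at all times (K = 0.720 L mol⁻¹)
    X + J → D (k = 0.0190 L mol⁻¹ min⁻¹)

**Neighbour flask.** Larch with 0.51 M of X keeps its J charge but has 1.06 equiv of J to X. Reckoned from J, its turns stay 1.60, which puts X at 20.2%, yet this neighbour held 28.8%. Its X gives 1.24 turns, close to the break-even 1.27. In this neighbour, X stood at 28.8% and L at 28.7%.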